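**Retrosynthetic overview**
- Feature: ring C of calycopterin is a 2-aryl-3-methoxy-4-pyranone. C4, C3 and C2 together with ring B form the C(=O)–Cα=Cβ–aryl arm of a 2'-hydroxychalcone, which lacks only the O1–C2 bond and the oxygen on C3.
- Endgame: the 5-OH comes from the 5-OMe lying peri to C4=O (chelation-directed cleavage), the 4'-OH from a benzyl ether, and the 3-OMe from the flavonol 3-OH.
- Key disconnection: O1–C2 and C3–O are made together by alkaline peroxide oxidation of the chalcone. Cα=Cβ comes from Claisen–Schmidt condensation of 2'-hydroxy-3',4',5',6'-tetramethoxyacetophenone with 4-(benzyloxy)benzaldehyde.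
- The acetophenone comes from 3,4,5-trimethoxyphenol by C-acetylation, bromination of the single ring C–H then left, and CuBr-catalysed exchange of bromide for methoxide.
- Ring order: rings A and B are bought. Ring C is the only ring made, in step 5.

Key step: step 5

Remark on the chemistry: the target has no stereocentre. The only stereocentres on the route are those of the transient 3-hydroxyflavanone in the key step (racemic, one enantiomer drawn), and they are removed in the same flask.

**Step 1**
Reactants: 1 3,4,5-trimethoxyphenol
Product: 3 2'-hydroxy-4',5',6'-trimethoxyacetophenone, via 3,4,5-trimethoxyphenyl acetate 2 (not isolated)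
Conditions: Ac2O, BF3·OEt2, 70 °C; then H2O
Reagents that add atoms: acetic anhydride, CC(=O)OC(C)=O
Why: O-acetylation followed by BF3-promoted Fries rearrangement (Friedel–Crafts C-acylation) should place the acetyl group ortho to the phenol, because the two free ring positions of 1 are equivalent, the para position is blocked, and the first acyl group deactivates the ring towards a second.

**Step 2**
Reactants: 3 2'-hydroxy-4',5',6'-trimethoxyacetophenone
Product: 4 3'-bromo-2'-hydroxy-4',5',6'-trimethoxyacetophenone
Conditions: NBS (1.0 equiv), CH2Cl2, 0 °C → rt, dark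
Reagents that add atoms: N-bromosuccinimide, O=C1CCC(=O)N1Br
Why: Electrophilic aromatic bromination can only strike the one remaining ring C–H, which is activated by the ortho hydroxyl, the ortho methoxy and the para methoxy groups and should react well ahead of the enol of the hydrogen-bonded ketone.

**Step 3**
Reactants: 4 3'-bromo-2'-hydroxy-4',5',6'-trimethoxyacetophenone
Product: 5 2'-hydroxy-3',4',5',6'-tetramethoxyacetophenone
Conditions: NaOMe (MeOH solution, excess), CuBr (0.2 equiv), DMF, 110 °C, Ar; then 1 M HCl
Reagents that add atoms: sodium methoxide, C[O-].[Na+]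
Why: Ullmann-type copper-catalysed methoxylation of an aryl bromide is a reaction class that tolerates, and is helped by, an ortho phenoxide and a ring carbonyl group, as in the conversion of bromohydroxy aryl carbonyl compounds into their methoxy analogues.

**Step 4**
Reactants: 5 2'-hydroxy-3',4',5',6'-tetramethoxyacetophenone; 6 4-(benzyloxy)benzaldehyde
Product: 7 (E)-4-benzyloxy-2'-hydroxy-3',4',5',6'-tetramethoxychalcone
Conditions: KOH, EtOH, rt; then 1 M HCl
Reagents that add atoms: none
Why: Claisen–Schmidt (crossed aldol) condensation of the methyl ketone enolate with a non-enolisable aldehyde, followed by E1cB loss of water, should give the conjugated E-enone, and the phenoxide form keeps the product open as the chalcone.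

**Step 5**
Reactants: 7 (E)-4-benzyloxy-2'-hydroxy-3',4',5',6'-tetramethoxychalcone
Product: 9 4'-benzyloxy-3-hydroxy-5,6,7,8-tetramethoxyflavone, via trans-3-hydroxyflavanone 8 (not isolated)
Conditions: 30% aq H2O2 (excess), aq NaOH, MeOH–THF, 0 °C → rt; then 1 M HCl
Reagents that add atoms: hydrogen peroxide, OO
Why: This is an Algar–Flynn–Oyamada oxidation of a 2'-hydroxychalcone: the 2'-phenoxide of 7 adds to the enone β-carbon (O1–C2), the resulting enolate attacks H2O2 through its α-carbon (C3–O) to give 3-hydroxyflavanone 8, and further alkaline peroxide removes the hydrogens on C2 and C3 to leave flavonol 9. Ring C is the only ring closed, by a 6-endo-trig oxa-Michael addition of the phenoxide oxygen. The two stereocentres of 8 should arise trans (aryl and hydroxyl both equatorial, with C3 epimerisable in base) but are erased in the same flask, so 9 has none and no stereocontrol is needed. The selectivity that matters is bond formation at Cβ (six-membered flavonol) over attack at Cα of a chalcone epoxide (five-membered ring, then aurone), a diversion that the 6'-methoxy group encourages by twisting the carbonyl out of the plane of ring A. If part of 7 is epoxidised first, the para-benzyloxy donor of ring B stabilises positive character at the benzylic Cβ so that the phenoxide should still open the epoxide there, and the cold start should hold epoxidation back relative to direct cyclisation. The aryl methyl ethers and the benzyl ether are inert to cold alkaline peroxide.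

**Step 6**
Reactants: 9 4'-benzyloxy-3-hydroxy-5,6,7,8-tetramethoxyflavone
Product: 10 4'-benzyloxy-3,5,6,7,8-pentamethoxyflavone
Conditions: MeI, K2CO3, acetone, reflux
Reagents that add atoms: iodomethane, CI
Why: Williamson O-methylation of the acidic enolic 3-hydroxyl, the only free OH in 9, should proceed cleanly under mild carbonate conditions that leave every other group untouched.

**Step 7**
Reactants: 10 4'-benzyloxy-3,5,6,7,8-pentamethoxyflavone
Product: 12 calycopterin (5,4'-dihydroxy-3,6,7,8-tetramethoxyflavone), via bis(dichloroboryl) ether 11 (not isolated)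
Conditions: BCl3 (1 M in CH2Cl2, 4 equiv), C6HMe5 (3 equiv), CH2Cl2, −78 → 0 °C; then H2O, 1 M HCl
Reagents that add atoms: none
Why: In this chelation-directed Lewis acid ether cleavage, BCl3 bridges C4=O and the peri 5-methoxy oxygen in a six-membered chelate so that chloride removes only that methyl group, the same reagent ionises the aryl benzyl ether with pentamethylbenzene trapping the benzyl cation by Friedel–Crafts alkylation, and hydrolysis of 11 frees both phenols, while the 3-, 6-, 7- and 8-methyl ethers lack this activation at or below 0 °C.

**Compound list**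
1 | 3,4,5-trimethoxyphenol | COc1cc(O)cc(OC)c1OC | starting material
2 | 3,4,5-trimethoxyphenyl acetate (not isolated) | COc1cc(OC(C)=O)cc(OC)c1OC | intermediate
3 | 2'-hydroxy-4',5',6'-trimethoxyacetophenone [1-(6-hydroxy-2,3,4-trimethoxyphenyl)ethanone] | CC(=O)c1c(O)cc(OC)c(OC)c1OC | intermediate
4 | 3'-bromo-2'-hydroxy-4',5',6'-trimethoxyacetophenone | CC(=O)c1c(O)c(Br)c(OC)c(OC)c1OC | intermediate
5 | 2'-hydroxy-3',4',5',6'-tetramethoxyacetophenone | CC(=O)c1c(O)c(OC)c(OC)c(OC)c1OC | intermediate
6 | 4-(benzyloxy)benzaldehyde | O=Cc1ccc(OCc2ccccc2)cc1 | starting material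
7 | (E)-4-benzyloxy-2'-hydroxy-3',4',5',6'-tetramethoxychalcone | COc1c(OC)c(OC)c(C(=O)/C=C/c2ccc(OCc3ccccc3)cc2)c(O)c1OC | intermediate
8 | (±)-trans-4'-benzyloxy-3-hydroxy-5,6,7,8-tetramethoxyflavanone, (2R*,3R*), one enantiomer drawn (not isolated) | COc1c(OC)c(OC)c2c(c1OC)O[C@H](c1ccc(OCc3ccccc3)cc1)[C@@H](O)C2=O | intermediate
9 | 4'-benzyloxy-3-hydroxy-5,6,7,8-tetramethoxyflavone | COc1c(OC)c(OC)c2c(=O)c(O)c(-c3ccc(OCc4ccccc4)cc3)oc2c1OC | intermediate
10 | 4'-benzyloxy-3,5,6,7,8-pentamethoxyflavone | COc1c(OC)c(OC)c2c(=O)c(OC)c(-c3ccc(OCc4ccccc4)cc3)oc2c1OC | intermediate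
11 | 5,4'-bis(dichloroboryloxy)-3,6,7,8-tetramethoxyflavone, the boron on O5 also coordinated to C4=O (not isolated) | COc1c(OC)c(OB(Cl)Cl)c2c(=O)c(OC)c(-c3ccc(OB(Cl)Cl)cc3)oc2c1OC | intermediate
12 | calycopterin, 5,4'-dihydroxy-3,6,7,8-tetramethoxyflavone | COc1c(OC)c(O)c2c(=O)c(OC)c(-c3ccc(O)cc3)oc2c1OC | target

**Total step count:** 7
**Longest linear sequence:** 7 steps (1 → 12). Aldehyde 6 is bought and enters in step 4.

**Steps most likely to fail**

1. Step 5.
   - What may go wrong: ring closure may run through the α-carbon to the five-membered ring, the oxidation may stall at the 3-hydroxyflavanone stage, or peroxide may cleave the enone.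
   - Fallback: ring closure is separated from C3 oxygenation, setting out from 7. Catalytic I2 in DMSO at 120–130 °C cyclodehydrogenates 7 to 4'-benzyloxy-5,6,7,8-tetramethoxyflavone F1. Dimethyldioxirane (acetone–CH2Cl2, 0 °C) epoxidises the C2=C3 bond of F1 to (±)-4'-benzyloxy-2,3-epoxy-5,6,7,8-tetramethoxyflavanone F2. A trace of p-TsOH isomerises F2 to the flavonol, and the route is rejoined at 9.

2. Step 7.
   - What may go wrong: further methyl ethers may be lost (the 3-OMe through a five-membered chelate, the 6-OMe through the boron held on O5), or the benzyl cation may transfer to ring B.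
   - Fallback: the two cleavages are separated and the benzyl group is removed by reduction, setting out from 10. H2 (1 atm) over Pd/C in EtOAc–MeOH gives 4'-hydroxy-3,5,6,7,8-pentamethoxyflavone F3. AlCl3 in MeCN at 60–70 °C, followed by warm dilute HCl to break the aluminium chelate, then removes only the peri 5-methyl group and arrives at 12.

3. Step 3.
   - What may go wrong: bromine may be lost reductively, exchange may be incomplete at a bromide flanked by two ortho substituents, or base may drive self-condensation of the methyl ketone.
   - Fallback: the oxygen is installed by exchanging a carbon substituent for oxygen rather than by halide substitution, setting out from 3 and bypassing 4. Duff formylation (hexamethylenetetramine, TFA, 80 °C; then aq HCl) at the same free position gives 3-acetyl-2-hydroxy-4,5,6-trimethoxybenzaldehyde F4. Dakin oxidation (H2O2, aq NaOH, 0 °C → rt), in which the aldehyde should react ahead of the ketone, gives 2',3'-dihydroxy-4',5',6'-trimethoxyacetophenone F5. One equivalent of MeI with K2CO3 in acetone should methylate the 3'-hydroxyl, because the 2'-hydroxyl is tied up in the hydrogen bond to the acetyl carbonyl, and the route is rejoined at 5.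

**Further compounds**
F1 | step 5 | 4'-benzyloxy-5,6,7,8-tetramethoxyflavone | COc1c(OC)c(OC)c2c(=O)cc(-c3ccc(OCc4ccccc4)cc3)oc2c1OC
F2 | step 5 | (±)-4'-benzyloxy-2,3-epoxy-5,6,7,8-tetramethoxyflavanone (cis-fused epoxide, one enantiomer drawn) | COc1c(OC)c(OC)c2c(c1OC)O[C@]1(c3ccc(OCc4ccccc4)cc3)O[C@@H]1C2=O
F3 | step 7 | 4'-hydroxy-3,5,6,7,8-pentamethoxyflavone | COc1c(OC)c(OC)c2c(=O)c(OC)c(-c3ccc(O)cc3)oc2c1OC
F4 | step 3 | 3-acetyl-2-hydroxy-4,5,6-trimethoxybenzaldehyde | CC(=O)c1c(O)c(C=O)c(OC)c(OC)c1OC
F5 | step 3 | 2',3'-dihydroxy-4',5',6'-trimethoxyacetophenone | CC(=O)c1c(O)c(O)c(OC)c(OC)c1OC
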